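**Plan**
1. Labels: ring A is the central benzene ring, its carbons a1–a6 carrying in turn O1, H, O1', C3', C11 and C3. O1–C2–C3 is the first dihydrobenzofuran, ring B the resorcinol ring on C3 and C10, C3–ring B–C10–C11–a5–a6 the seven-membered ring, and O1'–C2'–C3' the second dihydrobenzofuran.
2. Retrosynthetic cuts, in order: the nine O–CH3 bonds; C2'–C3' (carbene C–H insertion) and a4–C3' (aryllithium acylation); C10–ring B (Friedel–Crafts closure of the seven-membered ring) and C10=C11 (Horner–Wadsworth–Emmons); C2–C3 (carbene C–H insertion); a6–C3 (Friedel–Crafts acylation).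
3. Forward order: ring A is carried from the start with a bromine holding a4; first dihydrobenzofuran (step 6), then seven-membered ring (step 8), then second dihydrobenzofuran (step 13). In this order ring B is the only 3,5-dimethoxyphenyl group present when the C10 cation is made.
4. Enabling feature: C3 is a diarylmethine carbon between ring A and ring B, so it can be carried as a diaryl ketone and turned into a diaryl carbene. Ring A bears ortho to it, on a1, the oxygen whose benzylic CH2 (the future C2) lies 1,5 to that carbene.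
5. Stereochemistry: C3 from Rh2(R-PTAD)4; C10 from C3 in the cationic cyclisation; C2 by acid equilibration to trans; C3' from Rh2(S-PTAD)4; C2' by equilibration to trans during the final ether cleavage.

Key step: step 6

Remark on descriptors: with the labels above the target is (2R,3R,10R,2'S,3'S). C2 bears the 4-hydroxyphenyl group, C10 and C2' each a 2,4-dihydroxyphenyl group, C3' the 3,5-dihydroxyphenyl group.
Assumption: Rh2(R-PTAD)4, dirhodium tetrakis[(R)-N-phthaloyl-(1-adamantyl)glycinate], is taken to deliver 3R; if the sense of induction is the opposite one, the two antipodal catalysts of steps 6 and 13 change places.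

**Step 1**
Reactants: 1 diethyl (3,5-dimethoxybenzyl)phosphonate
Product: 2 diethyl (2-bromo-3,5-dimethoxybenzyl)phosphonate
Conditions: NBS, MeCN, 0 °C to rt
Reagents that add atoms: N-bromosuccinimide, O=C1CCC(=O)N1Br
Why: Electrophilic aromatic bromination should go to C2 (para to one methoxy group, ortho to the other), the position between the two methoxy groups being the more hindered; the bromine holds the place of the later a4–C3' bond.

**Step 2**
Reactants: 2 diethyl (2-bromo-3,5-dimethoxybenzyl)phosphonate; 3 3,5-dimethoxybenzoyl chloride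
Product: 4 diethyl {[2-bromo-6-(3,5-dimethoxybenzoyl)-3,5-dimethoxyphenyl]methyl}phosphonate
Conditions: SnCl4, CH2Cl2, 0 °C to rt
Reagents that add atoms: none
Why: Friedel–Crafts acylation should take the one free ring position that is para to a methoxy group (a6), because acylation between the two methoxy groups would force the a3 methoxy group against the bromine; this makes the a6–C3 bond as a diaryl ketone.

**Step 3**
Reactants: 4 diethyl {[2-bromo-6-(3,5-dimethoxybenzoyl)-3,5-dimethoxyphenyl]methyl}phosphonate
Product: 5 diethyl {[2-bromo-6-(3,5-dimethoxybenzoyl)-5-hydroxy-3-methoxyphenyl]methyl}phosphonate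
Conditions: BCl3, CH2Cl2, −78 °C to 0 °C; H2O
Reagents that add atoms: none
Why: Chelation-controlled ether cleavage: BCl3 bound to the ketone oxygen should remove only the methyl group of the methoxy group ortho to the carbonyl (on a1), leaving the other methyl ethers and, in the cold, the phosphonate ester.

**Step 4**
Reactants: 5 diethyl {[2-bromo-6-(3,5-dimethoxybenzoyl)-5-hydroxy-3-methoxyphenyl]methyl}phosphonate; 6 4-methoxybenzyl chloride
Product: 7 diethyl {[2-bromo-6-(3,5-dimethoxybenzoyl)-3-methoxy-5-(4-methoxybenzyloxy)phenyl]methyl}phosphonate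
Conditions: K2CO3, n-Bu4NI (cat.), DMF, 60 °C
Reagents that add atoms: none
Why: Williamson ether synthesis on the hydrogen-bonded phenol installs the 4-methoxybenzyl group whose CH2 becomes C2 and whose aryl group becomes the 4-hydroxyphenyl group of the target.

**Step 5**
Reactants: 7 diethyl {[2-bromo-6-(3,5-dimethoxybenzoyl)-3-methoxy-5-(4-methoxybenzyloxy)phenyl]methyl}phosphonate
Product: 8 hydrazone of 7
Conditions: N2H4·H2O (excess), AcOH (cat.), n-BuOH, 110 °C
Reagents that add atoms: hydrazine monohydrate, O.NN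
Why: Condensation of the diaryl ketone with excess hydrazine should give the N-unsubstituted hydrazone, the ethers, the aryl bromide and the phosphonate ester being inert to hydrazine; forcing conditions are chosen because the carbonyl has two ortho substituents.

**Step 6**
Reactants: 8 hydrazone of 7
Product: 10 diethyl {[(2S,3R)-5-bromo-3-(3,5-dimethoxyphenyl)-6-methoxy-2-(4-methoxyphenyl)-2,3-dihydro-1-benzofuran-4-yl]methyl}phosphonate (cis), via diaryldiazomethane 9 (not isolated)
Conditions: MnO2, CH2Cl2, 0 °C, filter; then Rh2(R-PTAD)4 (1 mol %), CH2Cl2, 0 °C to rt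
Reagents that add atoms: none
Why: MnO2 dehydrogenates the hydrazone to the diaryldiazomethane 9, which loses N2 on Rh2(R-PTAD)4 to give a diaryl (donor/donor) rhodium carbene at C3; the electrophilic carbene carbon takes up the hydride-like benzylic hydrogen of the ortho 4-methoxybenzyl ether and the C2–C3 bond forms in the same asynchronous event. The closest known reaction type is the enantioselective intramolecular C–H insertion of diaryl carbenes, made from benzophenone hydrazones with MnO2 and Rh2(PTAD)4, into ortho benzyl ethers to give cis-2,3-diaryl-2,3-dihydrobenzofurans. The one ring closed is the dihydrofuran ring, by 1,5-C–H insertion, its five atoms being C3, a6, a1, O1 and C2. C3 is set by the chiral carboxylate ligands of the catalyst (reagent control); C2 is set relative to C3 by the compact insertion transition state, which should give the cis (2S) isomer, corrected to trans in step 8. The step needs site selectivity for the O–CH2–Ar hydrogen, which the substrate secures because this is the only C–H bond that is both activated (alpha to oxygen and to a 4-methoxyphenyl group) and 1,5 to the carbene, the CH2P hydrogens being 1,4 and able to give only a four-membered ring. It also needs a carbene that meets neither an alkene nor a free OH, which is why the phenol is capped in step 4 and the stilbene is built only in step 7.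

**Step 7**
Reactants: 10 cis-dihydrobenzofuran phosphonate; 11 2,4-dimethoxybenzaldehyde
Product: 12 (2S,3R)-5-bromo-4-[(E)-2-(2,4-dimethoxyphenyl)ethenyl]-3-(3,5-dimethoxyphenyl)-6-methoxy-2-(4-methoxyphenyl)-2,3-dihydro-1-benzofuran
Conditions: KOtBu, THF, 0 °C to 50 °C
Reagents that add atoms: none
Why: Horner–Wadsworth–Emmons olefination of the benzylic phosphonate anion with the aromatic aldehyde should give the E-stilbene and so installs C11 and C10 with the 2,4-dimethoxyphenyl group; it is placed after step 6 because an ortho alkenyl group would capture the diazo compound by electrocyclisation.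

**Step 8**
Reactants: 12 cis-dihydrobenzofuran stilbene
Product: 13 (2R,3R,10R)-a4-bromo-a3-methoxy tetracycle (trans first dihydrobenzofuran; seven-membered ring closed)
Conditions: TFA, CH2Cl2, −20 °C, then rt
Reagents that add atoms: none
Why: Protonation of the electron-rich stilbene at C11 gives the 2,4-dimethoxybenzylic cation at C10, which ring B, the only nucleophilic arene in reach, attacks through its ortho carbon in a Friedel–Crafts closure of the seven-membered ring (the known acid cyclisation of ε-viniferin-type stilbenes to the ampelopsin B skeleton), C3 setting C10 as R because the C10 aryl group takes the position perpendicular to ring B, away from its ortho methoxy group; on warming, the same acid reversibly ionises the 4-methoxybenzylic C2–O bond and the dihydrobenzofuran should reclose to the more stable trans (2R) isomer.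

**Step 9**
Reactants: 13 (2R,3R,10R)-a4-bromo-a3-methoxy tetracycle; 3 3,5-dimethoxybenzoyl chloride
Product: 15 (2R,3R,10R)-a4-(3,5-dimethoxybenzoyl)-a3-methoxy tetracycle, via aryllithium 14 (not isolated)
Conditions: n-BuLi, THF, −78 °C; then added to 3, THF, −78 °C to 0 °C
Reagents that add atoms: none
Why: Bromine–lithium exchange is faster than any deprotonation at −78 °C, and the hindered aryllithium, added to an excess of the acid chloride, should stop at the doubly ortho-substituted diaryl ketone (acylation of an organolithium).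

**Step 10**
Reactants: 15 (2R,3R,10R)-a4-(3,5-dimethoxybenzoyl)-a3-methoxy tetracycle
Product: 16 (2R,3R,10R)-a4-(3,5-dimethoxybenzoyl)-a3-hydroxy tetracycle
Conditions: MgI2·OEt2, toluene, 80 °C; dilute HCl
Reagents that add atoms: none
Why: Chelation-controlled demethylation: the Mg of MgI2, held between the new carbonyl oxygen and the ortho methoxy oxygen, lets iodide remove only that methyl group, under conditions mild enough for the trans dihydrobenzofuran.

**Step 11**
Reactants: 16 (2R,3R,10R)-a4-(3,5-dimethoxybenzoyl)-a3-hydroxy tetracycle; 17 2,4-dimethoxybenzyl alcohol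
Product: 18 (2R,3R,10R)-a4-(3,5-dimethoxybenzoyl)-a3-(2,4-dimethoxybenzyloxy) tetracycle
Conditions: PPh3, DIAD, THF, 0 °C to rt
Reagents that add atoms: none
Why: Mitsunobu etherification of the phenol with the primary benzylic alcohol under neutral conditions should give the acid-sensitive 2,4-dimethoxybenzyl ether whose CH2 becomes C2'.

**Step 12**
Reactants: 18 (2R,3R,10R)-a4-(3,5-dimethoxybenzoyl)-a3-(2,4-dimethoxybenzyloxy) tetracycle
Product: 19 hydrazone of 18
Conditions: N2H4·H2O (excess), AcOH (cat.), n-BuOH, 110 °C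
Reagents that add atoms: hydrazine monohydrate, O.NN
Why: Hydrazone formation as in step 5; the basic medium leaves the acid-labile benzyl ether and the dihydrobenzofuran untouched.

**Step 13**
Reactants: 19 hydrazone of 18
Product: 21 (2R,3R,10R,2'R,3'S)-nonamethyl ether of the target skeleton (second dihydrobenzofuran cis), via diaryldiazomethane 20 (not isolated)
Conditions: MnO2, CH2Cl2, 0 °C, filter; then Rh2(S-PTAD)4 (1 mol %), CH2Cl2, 0 °C to rt
Reagents that add atoms: none
Why: Same reaction type as step 6: the diaryl rhodium carbene at C3' inserts into the 1,5-related O–CH2 hydrogen of the 2,4-dimethoxybenzyl ether and closes the second dihydrofuran ring, the antipodal catalyst setting C3' as S by reagent control and the insertion giving the cis (2'R) isomer; the C10–H and C11–H bonds are held out of reach by the rigid seven-membered ring.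

**Step 14**
Reactants: 21 (2R,3R,10R,2'R,3'S)-nonamethyl ether
Product: 22 target CNP0283541.1 (2R,3R,10R,2'S,3'S)
Conditions: BBr3, CH2Cl2, −78 °C to rt; MeOH, H2O
Reagents that add atoms: none
Why: BBr3 cleaves all nine aryl methyl ethers (Lewis acid ether cleavage) and at the same time reversibly ionises the doubly oxygen-stabilised benzylic C2'–O bond, so that the second dihydrobenzofuran should reclose to the more stable trans (2'S) isomer, as known for cis-2,3-diaryl-dihydrobenzofurans; C3, C10 and C3' carry no leaving group and are not touched.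

**Compound list**
1 | diethyl (3,5-dimethoxybenzyl)phosphonate | CCOP(=O)(OCC)Cc1cc(OC)cc(OC)c1 | starting material
2 | diethyl (2-bromo-3,5-dimethoxybenzyl)phosphonate | CCOP(=O)(OCC)Cc1cc(OC)cc(OC)c1Br | intermediate
3 | 3,5-dimethoxybenzoyl chloride | COc1cc(OC)cc(c1)C(Cl)=O | starting material
4 | diethyl {[2-bromo-6-(3,5-dimethoxybenzoyl)-3,5-dimethoxyphenyl]methyl}phosphonate | CCOP(=O)(OCC)Cc1c(Br)c(OC)cc(OC)c1C(=O)c1cc(OC)cc(OC)c1 | intermediate
5 | diethyl {[2-bromo-6-(3,5-dimethoxybenzoyl)-5-hydroxy-3-methoxyphenyl]methyl}phosphonate | CCOP(=O)(OCC)Cc1c(Br)c(OC)cc(O)c1C(=O)c1cc(OC)cc(OC)c1 | intermediate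
6 | 4-methoxybenzyl chloride | COc1ccc(CCl)cc1 | starting material
7 | diethyl {[2-bromo-6-(3,5-dimethoxybenzoyl)-3-methoxy-5-(4-methoxybenzyloxy)phenyl]methyl}phosphonate | CCOP(=O)(OCC)Cc1c(Br)c(OC)cc(OCc2ccc(OC)cc2)c1C(=O)c1cc(OC)cc(OC)c1 | intermediate
8 | hydrazone of 7: diethyl {[2-bromo-6-[(3,5-dimethoxyphenyl)(hydrazinylidene)methyl]-3-methoxy-5-(4-methoxybenzyloxy)phenyl]methyl}phosphonate | CCOP(=O)(OCC)Cc1c(Br)c(OC)cc(OCc2ccc(OC)cc2)c1C(=NN)c1cc(OC)cc(OC)c1 | intermediate
9 | diaryldiazomethane: diethyl {[2-bromo-6-[diazo(3,5-dimethoxyphenyl)methyl]-3-methoxy-5-(4-methoxybenzyloxy)phenyl]methyl}phosphonate | CCOP(=O)(OCC)Cc1c(Br)c(OC)cc(OCc2ccc(OC)cc2)c1C(=[N+]=[N-])c1cc(OC)cc(OC)c1 | intermediate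
10 | diethyl {[(2S,3R)-5-bromo-3-(3,5-dimethoxyphenyl)-6-methoxy-2-(4-methoxyphenyl)-2,3-dihydro-1-benzofuran-4-yl]methyl}phosphonate (cis) | COc1ccc([C@H]2Oc3cc(OC)c(Br)c(CP(=O)(OCC)OCC)c3[C@H]2c2cc(OC)cc(OC)c2)cc1 | intermediate
11 | 2,4-dimethoxybenzaldehyde | COc1ccc(C=O)c(OC)c1 | starting material
12 | (2S,3R)-5-bromo-4-[(E)-2-(2,4-dimethoxyphenyl)ethenyl]-3-(3,5-dimethoxyphenyl)-6-methoxy-2-(4-methoxyphenyl)-2,3-dihydro-1-benzofuran | COc1ccc([C@H]2Oc3cc(OC)c(Br)c(/C=C/c4ccc(OC)cc4OC)c3[C@H]2c2cc(OC)cc(OC)c2)cc1 | intermediate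
13 | (2R,3R,10R)-a4-bromo-a3-methoxy tetracycle: trans-2-(4-methoxyphenyl)dihydrobenzofuran on ring A; C3 and a5 bridged by dimethoxy ring B and C10H(2,4-dimethoxyphenyl)–C11H2 | COc1ccc([C@@H]2Oc3cc(OC)c(Br)c4c3[C@H]2c2cc(OC)cc(OC)c2[C@@H](c2ccc(OC)cc2OC)C4)cc1 | intermediate
14 | aryllithium: 13 with Li in place of Br on a4 | COc1ccc([C@@H]2Oc3cc(OC)c([Li])c4c3[C@H]2c2cc(OC)cc(OC)c2[C@@H](c2ccc(OC)cc2OC)C4)cc1 | intermediate
15 | (2R,3R,10R)-a4-(3,5-dimethoxybenzoyl)-a3-methoxy tetracycle | COc1ccc([C@@H]2Oc3cc(OC)c(C(=O)c5cc(OC)cc(OC)c5)c4c3[C@H]2c2cc(OC)cc(OC)c2[C@@H](c2ccc(OC)cc2OC)C4)cc1 | intermediate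
16 | (2R,3R,10R)-a4-(3,5-dimethoxybenzoyl)-a3-hydroxy tetracycle | COc1ccc([C@@H]2Oc3cc(O)c(C(=O)c5cc(OC)cc(OC)c5)c4c3[C@H]2c2cc(OC)cc(OC)c2[C@@H](c2ccc(OC)cc2OC)C4)cc1 | intermediate
17 | 2,4-dimethoxybenzyl alcohol | COc1ccc(CO)c(OC)c1 | starting material
18 | (2R,3R,10R)-a4-(3,5-dimethoxybenzoyl)-a3-(2,4-dimethoxybenzyloxy) tetracycle | COc1ccc([C@@H]2Oc3cc(OCc6ccc(OC)cc6OC)c(C(=O)c5cc(OC)cc(OC)c5)c4c3[C@H]2c2cc(OC)cc(OC)c2[C@@H](c2ccc(OC)cc2OC)C4)cc1 | intermediate
19 | hydrazone of 18 | COc1ccc([C@@H]2Oc3cc(OCc6ccc(OC)cc6OC)c(C(=NN)c5cc(OC)cc(OC)c5)c4c3[C@H]2c2cc(OC)cc(OC)c2[C@@H](c2ccc(OC)cc2OC)C4)cc1 | intermediate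
20 | diaryldiazomethane from 19 | COc1ccc([C@@H]2Oc3cc(OCc6ccc(OC)cc6OC)c(C(=[N+]=[N-])c5cc(OC)cc(OC)c5)c4c3[C@H]2c2cc(OC)cc(OC)c2[C@@H](c2ccc(OC)cc2OC)C4)cc1 | intermediate
21 | (2R,3R,10R,2'R,3'S)-nonamethyl ether of the target skeleton (second dihydrobenzofuran cis) | COc1ccc([C@@H]2Oc3cc4c(c5c3[C@H]2c2cc(OC)cc(OC)c2[C@@H](c2ccc(OC)cc2OC)C5)[C@H](c2cc(OC)cc(OC)c2)[C@H](c2ccc(OC)cc2OC)O4)cc1 | intermediate
22 | CNP0283541.1, (2R,3R,10R,2'S,3'S) | Oc1ccc([C@@H]2Oc3cc4c(c5c3[C@H]2c2cc(O)cc(O)c2[C@@H](c2ccc(O)cc2O)C5)[C@H](c2cc(O)cc(O)c2)[C@@H](c2ccc(O)cc2O)O4)cc1 | target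

**Count**
Total steps: 14. Longest linear sequence: 14 steps (1 to 22); the building blocks 3, 6, 11 and 17 are bought.

**Steps most likely to fail**

Step 14. While nine ethers are being cleaved, the ring-opened benzylic cations may be captured by bromide or by a neighbouring electron-rich ring, or lose a proton, instead of reclosing; the equilibration at C2' may also stay incomplete. The fallback sets out from 21. Brief treatment with TFA in CH2Cl2 at 0 °C equilibrates C2' alone and gives the all-trans nonamethyl ether F1. The ethers are then cleaved not by a Lewis acid but by SN2 attack of thiolate (NaSEt, DMF, 140 °C, then dilute HCl), a basic medium in which no benzylic cation can form. The route comes back at 22.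

Step 8. The C2–O bond may ionise before the seven-membered ring has closed; the C2 cation would then add to the stilbene and close a five-membered carbocycle. The fallback sets out from 10. TFA in CH2Cl2 at rt, with no alkene present, equilibrates C2 and gives the trans phosphonate F2. Olefination with 11 (KOtBu, THF) gives the trans stilbene F3. A catalytic amount of p-TsOH in CH2Cl2 at −40 °C, too weak at that temperature to ionise the trans dihydrobenzofuran, then closes the seven-membered ring. The route comes back at 13.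

Step 12. Hydrazine may fail to condense with a carbonyl group shielded by two ortho substituents inside the polycycle; the same difficulty, in milder form, may show in step 5, where the same remedy serves. The fallback sets out from 18. LiN(SiMe3)2 in THF–toluene at 60 °C adds to the carbonyl and eliminates silanolate (aza-Peterson reaction) to give the N-trimethylsilyl ketimine F4. Methanol frees the N–H ketimine F5. Transimination with N2H4·H2O in ethanol, far easier than condensation with the ketone, then gives the hydrazone. The route comes back at 19.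

**Further compounds**
F1 | step 14 | all-trans (2R,3R,10R,2'S,3'S)-nonamethyl ether of the target | COc1ccc([C@@H]2Oc3cc4c(c5c3[C@H]2c2cc(OC)cc(OC)c2[C@@H](c2ccc(OC)cc2OC)C5)[C@H](c2cc(OC)cc(OC)c2)[C@@H](c2ccc(OC)cc2OC)O4)cc1
F2 | step 8 | diethyl {[(2R,3R)-5-bromo-3-(3,5-dimethoxyphenyl)-6-methoxy-2-(4-methoxyphenyl)-2,3-dihydro-1-benzofuran-4-yl]methyl}phosphonate (trans) | COc1ccc([C@@H]2Oc3cc(OC)c(Br)c(CP(=O)(OCC)OCC)c3[C@H]2c2cc(OC)cc(OC)c2)cc1
F3 | step 8 | (2R,3R)-5-bromo-4-[(E)-2-(2,4-dimethoxyphenyl)ethenyl]-3-(3,5-dimethoxyphenyl)-6-methoxy-2-(4-methoxyphenyl)-2,3-dihydro-1-benzofuran (trans) | COc1ccc([C@@H]2Oc3cc(OC)c(Br)c(/C=C/c4ccc(OC)cc4OC)c3[C@H]2c2cc(OC)cc(OC)c2)cc1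
F4 | step 12 | N-trimethylsilyl ketimine of 18 | COc1ccc([C@@H]2Oc3cc(OCc6ccc(OC)cc6OC)c(C(=N[Si](C)(C)C)c5cc(OC)cc(OC)c5)c4c3[C@H]2c2cc(OC)cc(OC)c2[C@@H](c2ccc(OC)cc2OC)C4)cc1
F5 | step 12 | N–H ketimine of 18 | COc1ccc([C@@H]2Oc3cc(OCc6ccc(OC)cc6OC)c(C(=N)c5cc(OC)cc(OC)c5)c4c3[C@H]2c2cc(OC)cc(OC)c2[C@@H](c2ccc(OC)cc2OC)C4)cc1
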